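Ring B (C5–C10) of the target carries oxygen at C6 and C9 and methyl groups at C8 and C10, the substitution pattern of 2,6-dimethyl-1,4-benzoquinone. Everything rests on a thermal Diels–Alder union of the siloxy diene holding C1–C4 with the quinone monoepoxide: ring A is closed through the C4–C5 and C1–C10 bonds in one operation, setting C5 and the quaternary C10. The catalytically installed C7–C8 epoxide, erased afterwards, steers the diene to one face; C5, C8, C6, C9 and C3 are then relayed from C10 by substrate control. The precursors are a flat, dearomatised enedione and an achiral diene.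

Key step: step 3

Remark on numbering: atoms are numbered as in the labdane skeleton of the target (ring A = C1–C5 and C10; ring B = C5–C10; side chain C11–C16; C17 on C8, C18/C19 on C4, C20 on C10); β is the face of C20, α the opposite face.

Assumption: the ammonium catalyst in step 1 is used as the pseudo-enantiomer that delivers (1S,6R)-2.

Step 1
Reactants: 1 2,6-dimethyl-1,4-benzoquinone
Product: 2 (1S,6R)-1,3-dimethyl-7-oxabicyclo[4.1.0]hept-3-ene-2,5-dione (the 7β,8β-monoepoxide of ring B)
Conditions: NaOCl (aq., 1.05 equiv), N-(anthracen-9-ylmethyl)cinchoninium or -cinchonidinium bromide (10 mol %, the salt that gives 2 being chosen by trial), toluene, −10 °C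
Reagents that add atoms: sodium hypochlorite, [Na+].[O-]Cl
Why: Weitz–Scheffer nucleophilic epoxidation under chiral phase-transfer catalysis, in which hypochlorite adds to the unsubstituted carbon C7 of one of the two equivalent C=C bonds inside the chiral ion pair, so the catalyst sets the C7/C8 configuration and the limiting oxidant should stop the reaction at the monoepoxide.

Step 2
Reactants: 3 4-methylpent-1-en-3-one
Product: 4 triisopropyl[(4-methylpenta-1,3-dien-3-yl)oxy]silane
Conditions: i-Pr3SiOTf, Et3N, CH2Cl2, 0 °C to rt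
Reagents that add atoms: triisopropylsilyl trifluoromethanesulfonate, CC(C)[Si](OS(=O)(=O)C(F)(F)F)(C(C)C)C(C)C
Why: Soft enolisation (silyl enol ether formation) at the only enolisable position, the isopropyl methine, should give the cross-conjugated 2-siloxy diene.

Step 3
Reactants: 2 (1S,6R)-1,3-dimethyl-7-oxabicyclo[4.1.0]hept-3-ene-2,5-dione; 4 triisopropyl[(4-methylpenta-1,3-dien-3-yl)oxy]silane
Product: 5 cis-fused cycloadduct 7β,8β-epoxy-4,4,8,10-tetramethyl-3-(triisopropylsilyloxy)decal-2-ene-6,9-dione with 5β-H and 10β-CH3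
Conditions: toluene, 100 °C, sealed tube, 2,6-di-tert-butyl-4-methylphenol (cat.)
Reagents that add atoms: none
Why: Thermal normal-demand Diels–Alder cycloaddition, concerted but asynchronous, of a 2-siloxy diene with a cyclohex-2-ene-1,4-dione, the closest known type being quinone and epoxyquinone Diels–Alder reactions with siloxy dienes. Ring A is closed in an intermolecular [4+2] mode in which C4–C5 and C1–C10 form suprafacially on both partners. C5 and C10 therefore arise cis to each other, and both new bonds form anti to the oxirane oxygen because the diene approaches the face of ring B opposite the epoxide, so the configuration set in step 1 fixes the quaternary C10. Regioselectivity is needed: the tetrasubstituted, siloxy-activated terminus C4 should bond to the unsubstituted carbon C5 (β to the C9 carbonyl) and the CH2 terminus C1 to the methyl-bearing C10, an orientation favoured both by the larger orbital coefficient at C4 and by avoidance of two adjacent quaternary carbons. Only one C=C is left in 2, so site selectivity does not arise, and no Lewis acid is used because coordination at the C6 carbonyl would reverse the polarisation of the dienophile.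

Step 4
Reactants: 5 cis-fused cycloadduct
Product: 7 trans-fused 4,4,8α,10β-tetramethyl-3-(triisopropylsilyloxy)decal-2-ene-6,9-dione with 5α-H, via cis-fused dione 6 (not isolated)
Conditions: SmI2 (4.5 equiv), THF/MeOH, −78 to 0 °C; then DBU, rt
Reagents that add atoms: none
Why: SmI2 should cleave both C–O bonds of the epoxide, each being α to a ketone (reduction of α-heterosubstituted ketones), and DBU then equilibrates the enolisable centres C5 and C8 to the trans-fused decalin with equatorial 8α-methyl (thermodynamic control, as in the 5β to 5α equilibration of 6-oxo steroids).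

Step 5
Reactants: 7 trans-fused 6,9-dione
Product: 8 6β-hydroxy-4,4,8α,10β-tetramethyl-3-(triisopropylsilyloxy)-trans-decal-2-en-9-one
Conditions: LiBH(s-Bu)3, THF, −78 °C; aq. NH4Cl
Reagents that add atoms: none
Why: The bulky hydride should reduce only the C6 ketone (C9 is flanked by quaternary C10 and branched C8) from the α face, the β face being shielded by the axial methyl groups on C4 and C10, to give the axial 6β-alcohol (diastereoselective ketone reduction).

Step 6
Reactants: 8 6β-hydroxy-9-ketone
Product: 9 9α,11-epoxide (spiro-oxirane at C9 with oxygen α and C11 β) of the 6β-hydroxy silyl enol ether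
Conditions: Me3S(O)I, NaH, DMSO, rt to 50 °C
Reagents that add atoms: trimethylsulfoxonium iodide, C[S+](C)(C)=O.[I-]
Why: Corey–Chaykovsky epoxidation with the sulfoxonium ylide, whose reversible betaine formation places the new C9–C11 bond equatorial (β) and the oxygen axial (α) as the target requires, while the silyl enol ether is inert to this nucleophilic reagent.

Step 7
Reactants: 9 9α,11-epoxide
Product: 10 9α-hydroxy-9β-vinyl compound (6β,9α-diol, C11=C12 vinyl group, C3 silyl enol ether)
Conditions: Me3SI, n-BuLi, THF, −10 °C to rt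
Reagents that add atoms: trimethylsulfonium iodide, C[S+](C)C.[I-]
Why: Dimethylsulfonium methylide should open the spiro-epoxide at its CH2 carbon (C11) and the γ-oxido sulfonium salt then loses dimethyl sulfide, giving the one-carbon homologated tertiary allylic alcohol with C9 untouched (epoxide to allylic alcohol homologation).

Step 8
Reactants: 10 6β,9α-diol with 9β-vinyl group
Product: 11 6β-acetoxy-9α-hydroxy-9β-vinyl silyl enol ether
Conditions: Ac2O, DMAP, pyridine, 50 °C
Reagents that add atoms: acetic anhydride, CC(=O)OC(C)=O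
Why: DMAP-catalysed acylation should esterify the only secondary alcohol, the tertiary allylic C9 hydroxyl being unreactive under these conditions.

Step 9
Reactants: 11 6β-acetoxy-9α-hydroxy-9β-vinyl silyl enol ether
Product: 13 6β-acetoxy-3β,9α-dihydroxy-9β-vinyl-4,4,8α,10β-tetramethyl-trans-decalin, via 3-ketone 12 (not isolated)
Conditions: Bu4NF, AcOH, THF, 0 °C; then MeOH, NaBH4, −20 °C
Reagents that add atoms: none
Why: Buffered fluoride cleaves the silyl enol ether to the C3 ketone, which NaBH4 should reduce by axial attack from the α face (the β face carries the axial 4β- and 10β-methyl groups) to the equatorial 3β-alcohol, while the hindered acetate survives.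

Step 10
Reactants: 13 6β-acetoxy-3β,9α-dihydroxy-9β-vinyl decalin; 14 3-bromofuran-2(5H)-one
Product: 16 target, 6β-acetoxy-3β,9α-dihydroxylabd-13-en-16,15-olide, via C12 alkylborane 15 (not isolated)
Conditions: 9-BBN (3.5 equiv), THF, rt to 50 °C; then 14, PdCl2(dppf) (5 mol %), AsPh3, Cs2CO3, DMF/H2O, rt
Reagents that add atoms: none
Why: Anti-Markovnikov hydroboration of the terminal vinyl group followed by B-alkyl Suzuki–Miyaura coupling with the α-bromobutenolide should form the C12–C13 bond and deliver the α-substituted butenolide directly.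

Compound list
1 | 2,6-dimethyl-1,4-benzoquinone | CC1=CC(=O)C=C(C)C1=O | starting material
2 | (1S,6R)-1,3-dimethyl-7-oxabicyclo[4.1.0]hept-3-ene-2,5-dione | C[C@]12O[C@H]1C(=O)C=C(C)C2=O | intermediate
3 | 4-methylpent-1-en-3-one | CC(C)C(=O)C=C | starting material
4 | triisopropyl[(4-methylpenta-1,3-dien-3-yl)oxy]silane | C=CC(O[Si](C(C)C)(C(C)C)C(C)C)=C(C)C | intermediate
5 | cis-fused (5β-H, 10β-CH3) 7β,8β-epoxy-4,4,8,10-tetramethyl-3-(triisopropylsilyloxy)decal-2-ene-6,9-dione | C[C@]12CC=C(O[Si](C(C)C)(C(C)C)C(C)C)C(C)(C)[C@H]1C(=O)[C@@H]3O[C@]3(C)C2=O | intermediate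
6 | cis-fused (5β-H) 4,4,8,10-tetramethyl-3-(triisopropylsilyloxy)decal-2-ene-6,9-dione, drawn with 8α-methyl (C8 equilibrates) | C[C@]12CC=C(O[Si](C(C)C)(C(C)C)C(C)C)C(C)(C)[C@H]1C(=O)C[C@@H](C)C2=O | intermediate (not isolated)
7 | trans-fused (5α-H) 4,4,8α,10β-tetramethyl-3-(triisopropylsilyloxy)decal-2-ene-6,9-dione | C[C@]12CC=C(O[Si](C(C)C)(C(C)C)C(C)C)C(C)(C)[C@@H]1C(=O)C[C@@H](C)C2=O | intermediate
8 | 6β-hydroxy-4,4,8α,10β-tetramethyl-3-(triisopropylsilyloxy)-trans-decal-2-en-9-one | C[C@]12CC=C(O[Si](C(C)C)(C(C)C)C(C)C)C(C)(C)[C@@H]1[C@H](O)C[C@@H](C)C2=O | intermediate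
9 | 9α,11-epoxy-6β-hydroxy-4,4,8α,10β-tetramethyl-3-(triisopropylsilyloxy)-trans-decal-2-ene (spiro-oxirane at C9) | C[C@]12CC=C(O[Si](C(C)C)(C(C)C)C(C)C)C(C)(C)[C@@H]1[C@H](O)C[C@@H](C)[C@]23CO3 | intermediate
10 | 6β,9α-dihydroxy-9β-vinyl-4,4,8α,10β-tetramethyl-3-(triisopropylsilyloxy)-trans-decal-2-ene | C[C@]12CC=C(O[Si](C(C)C)(C(C)C)C(C)C)C(C)(C)[C@@H]1[C@H](O)C[C@@H](C)[C@]2(O)C=C | intermediate
11 | 6β-acetoxy-9α-hydroxy-9β-vinyl-4,4,8α,10β-tetramethyl-3-(triisopropylsilyloxy)-trans-decal-2-ene | C[C@]12CC=C(O[Si](C(C)C)(C(C)C)C(C)C)C(C)(C)[C@@H]1[C@H](OC(C)=O)C[C@@H](C)[C@]2(O)C=C | intermediate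
12 | 6β-acetoxy-9α-hydroxy-9β-vinyl-4,4,8α,10β-tetramethyl-trans-decalin-3-one | C[C@]12CCC(=O)C(C)(C)[C@@H]1[C@H](OC(C)=O)C[C@@H](C)[C@]2(O)C=C | intermediate (not isolated)
13 | 6β-acetoxy-3β,9α-dihydroxy-9β-vinyl-4,4,8α,10β-tetramethyl-trans-decalin | C[C@]12CC[C@H](O)C(C)(C)[C@@H]1[C@H](OC(C)=O)C[C@@H](C)[C@]2(O)C=C | intermediate
14 | 3-bromofuran-2(5H)-one | O=C1OCC=C1Br | starting material
15 | B-alkyl-9-borabicyclo[3.3.1]nonane carrying the boron on C12 of 13 | C[C@]12CC[C@H](O)C(C)(C)[C@@H]1[C@H](OC(C)=O)C[C@@H](C)[C@]2(O)CCB1C2CCCC1CCC2 | intermediate (not isolated)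
16 | 6β-acetoxy-3β,9α-dihydroxylabd-13-en-16,15-olide | C[C@]12CC[C@H](O)C(C)(C)[C@@H]1[C@H](OC(C)=O)C[C@@H](C)[C@]2(O)CCC1=CCOC1=O | target

Total step count: 10. Longest linear sequence: 9 steps (steps 1 and 3 to 10; step 2 is a one-step branch).

Steps most likely to fail

Step 1. The phase-transfer epoxidation may give low enantioselectivity or run on to the bis-epoxide. Fallback, setting out from 1 and returning at 2: a Diels–Alder reaction of 1 with cyclopentadiene under a chiral cationic oxazaborolidine catalyst (3,3-diphenyl-1-(2-methylphenyl)tetrahydropyrrolo[1,2-c][1,3,2]oxazaborole as the single enantiomer leading to 2, activated with HNTf2, CH2Cl2, −78 °C) should give the endo cyclopentadiene adduct F1. Alkaline H2O2 should then epoxidise the remaining enedione C=C from the convex face, syn to the ring-fusion methyl, to give the epoxy adduct F2. Flash vacuum pyrolysis (retro-Diels–Alder) expels cyclopentadiene and returns 2.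

Step 6. The sulfoxonium ylide may fail to add to the hindered C9 ketone and only enolise it. Fallback, setting out from 8 and returning at 13, with methylenation and peracid epoxidation after the oxidation-labile enol ether has been exchanged:
- Bu4NF/AcOH, then NaBH4, should give the 3β,6β-dihydroxy-9-ketone F6.
- t-BuMe2SiCl/imidazole should silylate only the equatorial 3β-hydroxyl to give silyl ether F7.
- Wittig methylenation (Ph3P=CH2, toluene, 90 °C) should give the 9(11)-methylene compound F8.
- mCPBA should attack from the α face, away from the C10 methyl, to give the 9α,11-epoxide F9.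
- Me3SI/n-BuLi should give the 9β-vinyl carbinol F10.
- Ac2O/DMAP should give the 6β-acetate F11, and HF·pyridine removes the silyl ether to return 13.

Step 3. The Z-methyl on the diene terminus may make the cycloaddition so slow that the diene is lost by 1,5-hydrogen shift, or facial and regiochemical control may erode at the temperature needed. Fallback, setting out from 3 and 2 and returning at 5, an anionic double Michael annulation: Me3SiCl/Et3N should convert 3 into the trimethylsilyl dienol ether F3, and MeLi releases the cross-conjugated lithium dienolate F4. At −78 °C this should add through C4 to the unsubstituted carbon C5 of 2, anti to the epoxide, and the resulting C10 enolate should close onto the vinyl ketone terminus C1 (6-endo Michael) to give the lithium enolate of the annulation product F5. O-silylation with i-Pr3SiOTf returns 5.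

Further compounds
F1 | step 1 | endo cyclopentadiene adduct of 1 (2,4-dimethyltricyclo[6.2.1.0(2,7)]undeca-4,9-diene-3,6-dione) | C[C@@]12C(=O)C(C)=CC(=O)[C@@H]1[C@@H]3C=C[C@H]2C3
F2 | step 1 | 4,5-epoxide of F1, oxygen on the convex face | C[C@@]12C(=O)[C@@]4(C)O[C@H]4C(=O)[C@@H]1[C@@H]3C=C[C@H]2C3
F3 | step 3 | trimethyl[(4-methylpenta-1,3-dien-3-yl)oxy]silane | C=CC(O[Si](C)(C)C)=C(C)C
F4 | step 3 | lithium 4-methylpenta-1,3-dien-3-olate | [Li+].[O-]C(C=C)=C(C)C
F5 | step 3 | lithium C3 enolate of the cis-fused epoxy annulation product | [Li+].C[C@]12CC=C([O-])C(C)(C)[C@H]1C(=O)[C@@H]3O[C@]3(C)C2=O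
F6 | step 6 | 3β,6β-dihydroxy-4,4,8α,10β-tetramethyl-trans-decalin-9-one | C[C@]12CC[C@H](O)C(C)(C)[C@@H]1[C@H](O)C[C@@H](C)C2=O
F7 | step 6 | 3β-(tert-butyldimethylsilyloxy)-6β-hydroxy-4,4,8α,10β-tetramethyl-trans-decalin-9-one | C[C@]12CC[C@H](O[Si](C)(C)C(C)(C)C)C(C)(C)[C@@H]1[C@H](O)C[C@@H](C)C2=O
F8 | step 6 | 9(11)-methylene compound from F7 | C[C@]12CC[C@H](O[Si](C)(C)C(C)(C)C)C(C)(C)[C@@H]1[C@H](O)C[C@@H](C)C2=C
F9 | step 6 | 9α,11-epoxide of F8 | C[C@]12CC[C@H](O[Si](C)(C)C(C)(C)C)C(C)(C)[C@@H]1[C@H](O)C[C@@H](C)[C@]23CO3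
F10 | step 6 | 3β-(tert-butyldimethylsilyloxy)-6β,9α-dihydroxy-9β-vinyl compound | C[C@]12CC[C@H](O[Si](C)(C)C(C)(C)C)C(C)(C)[C@@H]1[C@H](O)C[C@@H](C)[C@]2(O)C=C
F11 | step 6 | 6β-acetate of F10 | C[C@]12CC[C@H](O[Si](C)(C)C(C)(C)C)C(C)(C)[C@@H]1[C@H](OC(C)=O)C[C@@H](C)[C@]2(O)C=C
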